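West, south and north share one charge and differ in temperature; gamma and theta are earlier runs of that recipe with other monomer charges, and theta stands at the temperature of south.

the same everywhere: pre-initiator 0.16 mM; impurity 74 µM
- gamma: free monomer 6.7 mM; transfer agent 1 mM; temperature 15 °C; run made earlier
- theta: free monomer 15 mM; transfer agent 1 mM; temperature 40 °C; run made earlier
- west: free monomer 10 mM; transfer agent 1.00 mM; temperature 60 °C; time 8.0 h
- south: free monomer 10 mM; transfer agent 1.00 mM; temperature 40 °C; time 8.0 h
- north: free monomer 10 mM; transfer agent 1.00 mM; temperature 20 °C; time 8.0 h

| gamma: time / h | gamma: monomer in chains / % | theta: time / h | theta: monomer in chains / % |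
|---|---|---|---|
| 10.0 | 0 | 1.00 | 2.3 |
| 20.0 | 0 | 4.00 | 35.1 |
| 30.0 | 5.7 | 5.00 | 46.0 |
| 40.0 | 9.4 | 8.00 | 59.2 |
| 50.0 | 20.3 | 15.0 | 65.4 |

(standard deviation of a reading: 1 percentage point)

1. the flask that comes out highest in amount of monomer in chains, in percent of the free monomer charged, or "all alike" when all lie within 1.5 percentage points (west / south / north / all alike)
2. monomer in chains at the end, in percent of the free monomer charged, west
3. monomer in chains at the end, in percent of the free monomer charged, south
4. monomer in chains at the end, in percent of the free monomer charged, north

Gamma reads 0% at 20.0 h, so something holds the chains back at first, and theta also starts slowly, with 2.3% at 1.00 h. But theta then flattens, reading 65.4% at 15.0 h, a gain of 6.2 percentage points since 8.00 h.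

So I work with the fraction left, which the last reading of theta puts at 34.6%. I define the stop depth Λ as the natural logarithm of free monomer charged over free monomer left at the stop: 1.06. My reading is a dead-end polymerization, pseudo-first-order in free monomer, and in such a flask the fraction left does not follow the monomer charge. South, at the temperature of theta, should therefore read as theta did at 8.00 h, namely 59.2%.

Gamma reads 20.3% at 50.0 h, while theta reads 35.1% at 4.00 h; the two differ in charge and temperature, but in my reading the charge does not enter, so I credit the warmth. So I let west reach its stop by 8.0 h, and I assume the same Λ there, which gives 65.4% in chains, above my south. North is warmer than gamma, but north is read at 8.0 h and gamma still read 0% at 20.0 h, so I put north near zero.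

The forecast differs from me: it says south, with west 3%, south 44% and north 0%, and it holds of west that “the equilibrium monomer level probably reaches about 10 mM or more at 60 °C, so little polymer forms”.

West gives 66.8%, south 60.9% and north 1.43%, which puts west highest.

    living end + transfer agent → dead chain (kL = 0.0587 M⁻¹ s⁻¹, Ea = 53.0 kJ mol⁻¹)
    initiator + impurity → spent initiator (k = 510 M⁻¹ s⁻¹, Ea = 36.0 kJ mol⁻¹)
    free monomer + living end → monomer in chains + living end, rate k3*[living end]*[free monomer] (k = 0.713 M⁻¹ s⁻¹, Ea = 53.0 kJ mol⁻¹)
    free monomer + initiator → living end + monomer in chains (k = 0.163 M⁻¹ s⁻¹, Ea = 59.0 kJ mol⁻¹)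
    pre-initiator → initiator (k = 1.04 × 10⁻⁵ s⁻¹, Ea = 91.0 kJ mol⁻¹)
    (constants at 20 °C)

The rate constants of growth of a living end and of its death on the transfer agent stand at 12.1 to one, with equal activation energies, and west ends at Λ = 1.10 against the 1.06 read from theta. Carried to the repeat of north at 45 °C, the value from theta leaves 34.6% of the free monomer, and that flask holds 33.9% at 8.00 h.

All runs stem from a simulated flask with constants of no real substance.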